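**Plan**

- Cuts, in retrosynthetic order: O5–SEM; the C1′ methyl back to CO2Me; C1′–C2″ (enolate alkylation); C2″–I back to a C1″=C2″ vinyl group; C3=C4 of the pyran ring B (metathesis); three C=CH2 bonds (Wittig); O1–C2 (phenoxide plus bromomalonate).
- Enabling feature: C2 of ring B carries O1, CH3, the ring alkene carbon C3 and the chain carbon C1″. With the chain shortened to C1″=C2″, the last two arms are identical vinyl groups and C2 is prochiral. Closing C3=C4 onto the aryl-bound carbon C4 then makes C2 a stereocentre.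
- Forward order: ring A (arene) is fully oxygenated and etherified (steps 1–5) and the triene is unmasked (6–8). Ring B closes (9) and the spare vinyl group becomes the two-carbon link (10–11). Ring C is made separately (12–16), attached (17) and trimmed (18–20).
- Stereochemistry: C2 comes from a chiral Mo biphenolate that selects between enantiotopic groups. C2′ comes from a CBS reduction relayed by [3,3] chirality transfer. C1′ comes from alkylation of an ester enolate anti to the C2′ methyl. The target is (2R,1′S,2′S), with the C1′ and C2′ methyl groups cis.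

Key step: step 9

Conventions: SEM = CH2OCH2CH2SiMe3. C1″ is the chain carbon on C2 and C2″ the one on C1′. Ring C is numbered C1′ (quaternary) to C6′.

Note: which enantiomer of the biphenolate complex gives the (R)-configured ring-closure product is not asserted. The sense of induction must be checked there, and both enantiomers of the complex are equally available.

Remark: all 2H-chromenes are handled in the dark and below about 50 °C, because reversible electrocyclic opening of ring B would racemise C2.

**Step 1**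
Reactants: 1 1,2,3,4-tetramethoxybenzene
Product: 4 2,3,4,5-tetramethoxyphenol, via aryllithium 2 (not isolated), via arylboronate 3 (not isolated)
Conditions: n-BuLi, TMEDA, THF, 0 °C; B(OMe)3, −78 °C → rt; H2O2, AcOH, 0 °C
Reagents that add atoms: hydrogen peroxide, OO
Why: Directed ortho-lithiation next to a methoxy group (the two free positions are equivalent), borylation and peroxide oxidation of the aryl boronate is the standard conversion of an anisole C–H into a phenol.

**Step 2**
Reactants: 4 2,3,4,5-tetramethoxyphenol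
Product: 5 2-hydroxy-3,4,5,6-tetramethoxybenzaldehyde
Conditions: MgCl2, Et3N, (CH2O)n, MeCN, reflux; dilute HCl
Reagents that add atoms: paraformaldehyde (formaldehyde unit), C=O
Why: Casnati–Skattebøl ortho-formylation, in which the magnesium phenoxide directs formaldehyde to the single free ring carbon (ortho to OH) and a second formaldehyde accepts hydride to give the salicylaldehyde.

**Step 3**
Reactants: 5 2-hydroxy-3,4,5,6-tetramethoxybenzaldehyde; 6 diethyl 2-bromo-2-methylpropanedioate
Product: 7 diethyl 2-(2-formyl-3,4,5,6-tetramethoxyphenoxy)-2-methylpropanedioate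
Conditions: Cs2CO3, DMF, 50 °C
Reagents that add atoms: none
Why: Williamson-type O-alkylation of the kind used for fibrate ethers, where the two esters activate the tertiary C–Br bond towards the caesium phenoxide and the fully substituted ring excludes C-alkylation and ring bromination.

**Step 4**
Reactants: 7 diethyl 2-(2-formyl-3,4,5,6-tetramethoxyphenoxy)-2-methylpropanedioate
Product: 8 diethyl 2-(2-formyl-3-hydroxy-4,5,6-trimethoxyphenoxy)-2-methylpropanedioate
Conditions: BCl3, CH2Cl2, −78 → 0 °C; aq. NaHCO3
Reagents that add atoms: none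
Why: Chelation-directed aryl methyl ether cleavage, in which BCl3 held between the formyl oxygen and the only remaining ortho methoxy group expels MeCl, while the other ortho oxygen bears a tertiary, doubly ester-deactivated carbon that can neither undergo SN2 attack nor ionise.

**Step 5**
Reactants: 8 diethyl 2-(2-formyl-3-hydroxy-4,5,6-trimethoxyphenoxy)-2-methylpropanedioate
Product: 9 diethyl 2-[2-formyl-4,5,6-trimethoxy-3-(SEM-oxy)phenoxy]-2-methylpropanedioate
Conditions: NaH, SEMCl, DMF, 0 °C → rt
Reagents that add atoms: 2-(trimethylsilyl)ethoxymethyl chloride, C[Si](C)(C)CCOCCl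
Why: Williamson etherification of the sodium phenoxide with a reactive chloromethyl ether; SEM withstands hydride, ylide, amide base and the Mo alkylidene and is removed at the end by fluoride rather than by acid, which the electron-rich chromene would not tolerate.

**Step 6**
Reactants: 9 diethyl 2-[2-formyl-4,5,6-trimethoxy-3-(SEM-oxy)phenoxy]-2-methylpropanedioate
Product: 10 2-[2-(hydroxymethyl)-4,5,6-trimethoxy-3-(SEM-oxy)phenoxy]-2-methylpropane-1,3-diol
Conditions: LiAlH4, THF, 0 °C; aq. NaOH work-up
Reagents that add atoms: none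
Why: Exhaustive LiAlH4 reduction of an aldehyde and a 2,2-disubstituted malonate to primary alcohols is routine and leaves the aryl ethers and SEM untouched.

**Step 7**
Reactants: 10 2-[2-(hydroxymethyl)-4,5,6-trimethoxy-3-(SEM-oxy)phenoxy]-2-methylpropane-1,3-diol
Product: 11 2-[2-formyl-4,5,6-trimethoxy-3-(SEM-oxy)phenoxy]-2-methylpropanedial
Conditions: (COCl)2, DMSO, CH2Cl2, −78 °C; Et3N, −78 → 0 °C; used crude
Reagents that add atoms: none
Why: Swern oxidation, in which all three hydroxyl groups become alkoxysulfonium salts before base is added, so no β-hydroxy aldehyde meets Et3N (no retro-aldol loss of formaldehyde) and none of the aldehydes formed can enolise.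

**Step 8**
Reactants: 11 2-[2-formyl-4,5,6-trimethoxy-3-(SEM-oxy)phenoxy]-2-methylpropanedial
Product: 12 1-ethenyl-3,4,5-trimethoxy-2-[(3-methylpenta-1,4-dien-3-yl)oxy]-6-(SEM-oxy)benzene
Conditions: Ph3PCH3Br, KN(SiMe3)2, THF, 0 °C; 11, −78 °C → rt; Et3N-washed silica
Reagents that add atoms: methyltriphenylphosphonium bromide, C[P+](c1ccccc1)(c1ccccc1)c1ccccc1.[Br-]
Why: Threefold Wittig methylenation with the non-stabilised ylide, as used to turn 2,2-disubstituted malonaldehydes into 3,3-disubstituted penta-1,4-dienes, gives an achiral triene whose Claisen rearrangement is blocked because both ortho positions and the para position are substituted.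

**Step 9**
Reactants: 12 1-ethenyl-3,4,5-trimethoxy-2-[(3-methylpenta-1,4-dien-3-yl)oxy]-6-(SEM-oxy)benzene
Product: 13 (2R)-2-ethenyl-6,7,8-trimethoxy-2-methyl-5-(SEM-oxy)-2H-chromene
Conditions: Mo(N-2,6-i-Pr2C6H3)(CHCMe2Ph)[3,3′-di-tert-butyl-5,5′,6,6′-tetramethylbiphenyl-2,2′-diolate] (5–10 mol %, enantiomer chosen for the (2R)-chromene), C6H6, 22 °C, N2, vessel vented to remove C2H4
Reagents that add atoms: none
Why: The neophylidene is exchanged for a substrate alkylidene at C4 (loading at a carbinol vinyl group is degenerate and reversible), Mo=C4 adds across one of the two vinyl groups on C2 to give a molybdacyclobutane, and cycloreversion releases 13 and Mo=CH2, which re-enters the cycle with loss of ethylene. The closest known reaction type is the Mo-diolate-catalysed enantioselective ring-closing metathesis of achiral trienyl ethers, tertiary ethers included, together with the established metathesis closure of 2-vinylaryl allyl ethers to 2H-chromenes. Ring B is closed by olefin metathesis, a [2+2] cycloaddition/cycloreversion that forms C3=C4 within a six-membered ring. C2, the only new stereocentre, is set by the chiral biphenolate and the bulky arylimido ligand, whose pocket lets only one enantiotopic vinyl group reach the Mo=C bond while CH3 and the spectator vinyl group occupy the less crowded sites. The step needs group selectivity between the two vinyl groups and ring closure in preference to cross-metathesis: the vinyl groups cannot close on each other (three-membered ring), and every alkene is flanked by a fully substituted carbon or by two ortho substituents, so dimerisation is slow. The cis-styrenyl C3=C4 bond and the neopentyl-type vinyl group of 13 re-enter the cycle reluctantly, and venting ethylene keeps the closure under kinetic control.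

**Step 10**
Reactants: 13 (2R)-2-ethenyl-6,7,8-trimethoxy-2-methyl-5-(SEM-oxy)-2H-chromene
Product: 15 2-[(2R)-6,7,8-trimethoxy-2-methyl-5-(SEM-oxy)-2H-chromen-2-yl]ethan-1-ol, via B-alkyl-9-BBN adduct 14 (not isolated)
Conditions: 9-BBN, THF, 0 °C → rt; NaOH, H2O2, 0 °C
Reagents that add atoms: hydrogen peroxide, OO
Why: Brown hydroboration–oxidation, in which 9-BBN adds anti-Markovnikov to the monosubstituted vinyl group far faster than to the hindered 1,2-disubstituted C3=C4, and boron ends on C2″, too far from O1 for β-elimination.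

**Step 11**
Reactants: 15 2-[(2R)-6,7,8-trimethoxy-2-methyl-5-(SEM-oxy)-2H-chromen-2-yl]ethan-1-ol
Product: 16 (2R)-2-(2-iodoethyl)-6,7,8-trimethoxy-2-methyl-5-(SEM-oxy)-2H-chromene
Conditions: PPh3, I2, imidazole, CH2Cl2, 0 °C
Reagents that add atoms: iodine, [I][I]
Why: Appel-type (Garegg–Samuelsson) iodination of an unhindered primary alcohol proceeds under buffered conditions that spare SEM and the chromene.

**Step 12**
Reactants: 17 (3E)-3-methylpent-3-en-2-one
Product: 18 (2S,3E)-3-methylpent-3-en-2-ol
Conditions: (R)-2-methyl-CBS-oxazaborolidine (10 mol %), catecholborane, toluene, −78 °C; MeOH, aq. NaOH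
Reagents that add atoms: none
Why: Corey–Bakshi–Shibata reduction, in which the oxazaborolidine binds the ketone with the branched alkenyl group as the large substituent and delivers hydride 1,2 to one face, so the (R)-catalyst gives the (S)-carbinol.

**Step 13**
Reactants: 18 (2S,3E)-3-methylpent-3-en-2-ol; 19 hex-5-enoic acid
Product: 20 (2S,3E)-3-methylpent-3-en-2-yl hex-5-enoate
Conditions: DCC, DMAP (cat.), CH2Cl2, 0 °C → rt
Reagents that add atoms: none
Why: Steglich esterification acylates the secondary allylic alcohol at oxygen without touching the carbinol stereocentre.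

**Step 14**
Reactants: 20 (2S,3E)-3-methylpent-3-en-2-yl hex-5-enoate
Product: 23 (3S,4E)-2-(but-3-enyl)-3,4-dimethylhex-4-enoic acid (C2 epimers), via silyl ketene acetal 21 (not isolated), via trimethylsilyl ester 22 (not isolated)
Conditions: LiN(i-Pr)2, THF, −78 °C; Me3SiCl; −78 °C → rt, then 50 °C; dilute HCl
Reagents that add atoms: none
Why: Ireland–Claisen rearrangement, a suprafacial [3,3] shift through a transition state with the carbinol methyl pseudo-equatorial, transfers the (S)-carbinol configuration of the (E)-alkene to the new CH(CH3) centre (the future C2′), while the α-centre is inconsequential because it is enolised later.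

**Step 15**
Reactants: 23 (3S,4E)-2-(but-3-enyl)-3,4-dimethylhex-4-enoic acid
Product: 24 methyl (3S,4E)-2-(but-3-enyl)-3,4-dimethylhex-4-enoate
Conditions: K2CO3, MeI, DMF, rt
Reagents that add atoms: iodomethane, C[I]
Why: SN2 methylation of the carboxylate is a routine esterification that does not affect C3.

**Step 16**
Reactants: 24 methyl (3S,4E)-2-(but-3-enyl)-3,4-dimethylhex-4-enoate
Product: 25 methyl (2S)-2,3-dimethylcyclohex-3-ene-1-carboxylate (C1 epimers)
Conditions: RuCl2(H2IMes)(PCy3)(=CHPh) (second-generation Grubbs catalyst, 3–5 mol %), CH2Cl2, 40 °C, dilute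
Reagents that add atoms: none
Why: Ring-closing metathesis, in which the carbene formed at the terminal alkene attacks the trisubstituted alkene at its fully substituted carbon (the same bond pattern as cross-metathesis with 2-methylbut-2-ene), extrudes propene and fixes the C3′=C4′ position unambiguously.

**Step 17**
Reactants: 25 methyl (2S)-2,3-dimethylcyclohex-3-ene-1-carboxylate; 16 (2R)-2-(2-iodoethyl)-6,7,8-trimethoxy-2-methyl-5-(SEM-oxy)-2H-chromene
Product: 27 methyl (1R,2R)-2,3-dimethyl-1-{2-[(2R)-6,7,8-trimethoxy-2-methyl-5-(SEM-oxy)-2H-chromen-2-yl]ethyl}cyclohex-3-ene-1-carboxylate, via lithium enolate 26 (not isolated)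
Conditions: 25 (1.5 equiv), LiN(i-Pr)2, THF, −78 °C; DMPU; 16, −78 → −20 °C
Reagents that add atoms: none
Why: Ester enolate alkylation (SN2 on a primary iodide), in which the C2′ methyl is forced pseudo-axial by A(1,3) strain with the exocyclic enolate and A(1,2) strain with the C3′ methyl, so the iodide approaches the opposite face and C1′ carries the chain trans and the ester cis to that methyl.

**Step 18**
Reactants: 27 methyl (1R,2R)-2,3-dimethyl-1-{2-[(2R)-chromen-2-yl]ethyl}cyclohex-3-ene-1-carboxylate
Product: 28 [(1R,2R)-2,3-dimethyl-1-{2-[(2R)-6,7,8-trimethoxy-2-methyl-5-(SEM-oxy)-2H-chromen-2-yl]ethyl}cyclohex-3-en-1-yl]methanol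
Conditions: LiAlH4, Et2O, 0 °C → rt; aq. NaOH work-up
Reagents that add atoms: none
Why: LiAlH4 reduces even hindered quaternary esters to neopentyl alcohols and is inert to the alkenes, the aryl ethers and SEM.

**Step 19**
Reactants: 28 [(1R,2R)-2,3-dimethyl-1-{2-[(2R)-chromen-2-yl]ethyl}cyclohex-3-en-1-yl]methanol
Product: 30 (2R)-6,7,8-trimethoxy-2-methyl-5-(SEM-oxy)-2-{2-[(1S,2S)-1,2,3-trimethylcyclohex-3-en-1-yl]ethyl}-2H-chromene, via neopentyl triflate 29 (not isolated)
Conditions: Tf2O, 2,6-lutidine, CH2Cl2, −78 °C; then LiEt3BH (THF, excess), −78 → 0 °C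
Reagents that add atoms: none
Why: Sulfonate activation followed by SN2 hydride displacement works because a neopentyl triflate cannot eliminate and is displaced by triethylborohydride at or below 0 °C, where the aryl methyl ethers survive, unlike under the refluxing hydride that a mesylate would need.

**Step 20**
Reactants: 30 (2R)-6,7,8-trimethoxy-2-methyl-5-(SEM-oxy)-2-{2-[(1S,2S)-1,2,3-trimethylcyclohex-3-en-1-yl]ethyl}-2H-chromene
Product: 31 (2R)-6,7,8-trimethoxy-2-methyl-2-{2-[(1S,2S)-1,2,3-trimethylcyclohex-3-en-1-yl]ethyl}-2H-chromen-5-ol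
Conditions: Bu4NF, THF–DMPU, 45 °C, argon, dark; aqueous work-up
Reagents that add atoms: none
Why: Fluoride-induced SEM cleavage (attack at silicon, then loss of ethylene and formaldehyde) is eased by the phenoxide leaving group and avoids acid, so neither the chromene, C2 nor the trisubstituted alkene is endangered.

**Compound list**

1 | 1,2,3,4-tetramethoxybenzene | COc1ccc(OC)c(OC)c1OC | starting material
2 | (2,3,4,5-tetramethoxyphenyl)lithium | [Li]c1cc(OC)c(OC)c(OC)c1OC | intermediate
3 | dimethyl (2,3,4,5-tetramethoxyphenyl)boronate | COB(OC)c1cc(OC)c(OC)c(OC)c1OC | intermediate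
4 | 2,3,4,5-tetramethoxyphenol | COc1cc(O)c(OC)c(OC)c1OC | intermediate
5 | 2-hydroxy-3,4,5,6-tetramethoxybenzaldehyde | O=Cc1c(O)c(OC)c(OC)c(OC)c1OC | intermediate
6 | diethyl 2-bromo-2-methylpropanedioate | CCOC(=O)C(C)(Br)C(=O)OCC | starting material
7 | diethyl 2-(2-formyl-3,4,5,6-tetramethoxyphenoxy)-2-methylpropanedioate | CCOC(=O)C(C)(Oc1c(C=O)c(OC)c(OC)c(OC)c1OC)C(=O)OCC | intermediate
8 | diethyl 2-(2-formyl-3-hydroxy-4,5,6-trimethoxyphenoxy)-2-methylpropanedioate | CCOC(=O)C(C)(Oc1c(C=O)c(O)c(OC)c(OC)c1OC)C(=O)OCC | intermediate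
9 | diethyl 2-[2-formyl-4,5,6-trimethoxy-3-(SEM-oxy)phenoxy]-2-methylpropanedioate | CCOC(=O)C(C)(Oc1c(C=O)c(OCOCC[Si](C)(C)C)c(OC)c(OC)c1OC)C(=O)OCC | intermediate
10 | 2-[2-(hydroxymethyl)-4,5,6-trimethoxy-3-(SEM-oxy)phenoxy]-2-methylpropane-1,3-diol | CC(CO)(CO)Oc1c(CO)c(OCOCC[Si](C)(C)C)c(OC)c(OC)c1OC | intermediate
11 | 2-[2-formyl-4,5,6-trimethoxy-3-(SEM-oxy)phenoxy]-2-methylpropanedial | CC(C=O)(C=O)Oc1c(C=O)c(OCOCC[Si](C)(C)C)c(OC)c(OC)c1OC | intermediate
12 | 1-ethenyl-3,4,5-trimethoxy-2-[(3-methylpenta-1,4-dien-3-yl)oxy]-6-(SEM-oxy)benzene | C=Cc1c(OCOCC[Si](C)(C)C)c(OC)c(OC)c(OC)c1OC(C)(C=C)C=C | intermediate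
13 | (2R)-2-ethenyl-6,7,8-trimethoxy-2-methyl-5-(SEM-oxy)-2H-chromene | COc1c(OCOCC[Si](C)(C)C)c2c(c(OC)c1OC)O[C@](C)(C=C)C=C2 | intermediate
14 | 9-{2-[(2R)-6,7,8-trimethoxy-2-methyl-5-(SEM-oxy)-2H-chromen-2-yl]ethyl}-9-borabicyclo[3.3.1]nonane | COc1c(OCOCC[Si](C)(C)C)c2c(c(OC)c1OC)O[C@](C)(CCB1C3CCCC1CCC3)C=C2 | intermediate
15 | 2-[(2R)-6,7,8-trimethoxy-2-methyl-5-(SEM-oxy)-2H-chromen-2-yl]ethan-1-ol | COc1c(OCOCC[Si](C)(C)C)c2c(c(OC)c1OC)O[C@](C)(CCO)C=C2 | intermediate
16 | (2R)-2-(2-iodoethyl)-6,7,8-trimethoxy-2-methyl-5-(SEM-oxy)-2H-chromene | COc1c(OCOCC[Si](C)(C)C)c2c(c(OC)c1OC)O[C@](C)(CCI)C=C2 | intermediate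
17 | (3E)-3-methylpent-3-en-2-one | C/C=C(\C)C(C)=O | starting material
18 | (2S,3E)-3-methylpent-3-en-2-ol | C/C=C(\C)[C@H](C)O | intermediate
19 | hex-5-enoic acid | C=CCCCC(=O)O | starting material
20 | (2S,3E)-3-methylpent-3-en-2-yl hex-5-enoate | C=CCCCC(=O)O[C@@H](C)/C(C)=C/C | intermediate
21 | trimethylsilyl ketene acetal of 20 (acetal C=C geometry inconsequential) | C=CCCC=C(O[Si](C)(C)C)O[C@@H](C)/C(C)=C/C | intermediate
22 | trimethylsilyl (3S,4E)-2-(but-3-enyl)-3,4-dimethylhex-4-enoate (C2 epimers) | C=CCCC(C(=O)O[Si](C)(C)C)[C@H](C)/C(C)=C/C | intermediate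
23 | (3S,4E)-2-(but-3-enyl)-3,4-dimethylhex-4-enoic acid (C2 epimers) | C=CCCC(C(=O)O)[C@H](C)/C(C)=C/C | intermediate
24 | methyl (3S,4E)-2-(but-3-enyl)-3,4-dimethylhex-4-enoate (C2 epimers) | C=CCCC(C(=O)OC)[C@H](C)/C(C)=C/C | intermediate
25 | methyl (2S)-2,3-dimethylcyclohex-3-ene-1-carboxylate (C1 epimers) | COC(=O)C1CCC=C(C)[C@H]1C | intermediate
26 | lithium enolate of 25 | [Li]OC(OC)=C1CCC=C(C)[C@H]1C | intermediate
27 | methyl (1R,2R)-2,3-dimethyl-1-{2-[(2R)-6,7,8-trimethoxy-2-methyl-5-(SEM-oxy)-2H-chromen-2-yl]ethyl}cyclohex-3-ene-1-carboxylate | COc1c(OCOCC[Si](C)(C)C)c2c(c(OC)c1OC)O[C@](C)(CC[C@]1(C(=O)OC)CCC=C(C)[C@H]1C)C=C2 | intermediate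
28 | [(1R,2R)-2,3-dimethyl-1-{2-[(2R)-6,7,8-trimethoxy-2-methyl-5-(SEM-oxy)-2H-chromen-2-yl]ethyl}cyclohex-3-en-1-yl]methanol | COc1c(OCOCC[Si](C)(C)C)c2c(c(OC)c1OC)O[C@](C)(CC[C@]1(CO)CCC=C(C)[C@H]1C)C=C2 | intermediate
29 | trifluoromethanesulfonate of 28 | COc1c(OCOCC[Si](C)(C)C)c2c(c(OC)c1OC)O[C@](C)(CC[C@]1(COS(=O)(=O)C(F)(F)F)CCC=C(C)[C@H]1C)C=C2 | intermediate
30 | (2R)-6,7,8-trimethoxy-2-methyl-5-(SEM-oxy)-2-{2-[(1S,2S)-1,2,3-trimethylcyclohex-3-en-1-yl]ethyl}-2H-chromene | COc1c(OCOCC[Si](C)(C)C)c2c(c(OC)c1OC)O[C@](C)(CC[C@]1(C)CCC=C(C)[C@H]1C)C=C2 | intermediate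
31 | (2R)-6,7,8-trimethoxy-2-methyl-2-{2-[(1S,2S)-1,2,3-trimethylcyclohex-3-en-1-yl]ethyl}-2H-chromen-5-ol | COc1c(O)c2c(c(OC)c1OC)O[C@](C)(CC[C@]1(C)CCC=C(C)[C@H]1C)C=C2 | target

Total step count: 20.
Longest linear sequence: 15 steps (steps 1–11 and 17–20). The ring C branch contributes steps 12–16.

**Steps most likely to fail**

Step 9.
- What may go wrong: discrimination between the enantiotopic vinyl groups may be insufficient, because the two groups left on C2 (CH3 and vinyl) are similar in size. Loading of the catalyst onto the di-ortho-substituted styrene may be slow. The ortho oxygen atoms may sequester the alkylidene by chelation.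
- Fallback: setting out from 12, ring closure with the achiral complex RuCl2(H2IMes)(=CH-2-i-PrOC6H4) (second-generation Hoveyda–Grubbs catalyst; CH2Cl2, 40 °C) should give the racemic 2-ethenylchromene F1. Its enantiomers are separated by preparative supercritical-fluid chromatography on a polysaccharide chiral phase. The (R)-enantiomer is 13, where the route is rejoined, and the (S)-enantiomer F2 is set aside.

Step 8 (together with the handling of crude 11).
- What may go wrong: the non-enolisable 1,3-dialdehyde may suffer nucleophile-induced deformylation, hydration or oligomerisation before all three carbonyl groups are methylenated.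
- Fallback: setting out from 9, the aromatic aldehyde alone is methylenated (Ph3P=CH2, THF, −78 °C) to give the styrene diester F3. Treatment with i-Bu2AlH (toluene, −78 °C) converts both esters into the chelated bis(aluminium hemiacetal) F4. F4 is not warmed or worked up but is treated directly with excess Ph3P=CH2, so each aldehyde is released only in the presence of ylide. This one-flask reduction–olefination delivers 12 without the triol or the free dialdehyde.

Step 3.
- What may go wrong: substitution by the hindered, formyl-deactivated phenoxide at the tertiary carbon may be slow. The phenoxide may instead attack at bromine, or the reagent may lose HBr to give the methylenemalonate, followed by addition at the wrong carbon.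
- Fallback: setting out from 4, Rh2(OAc)4-catalysed O–H insertion of diethyl diazomalonate (CH2Cl2, rt) gives the aryloxymalonate F5. C-methylation (K2CO3, MeI, DMF) gives the methylated aryloxymalonate F6. Rieche formylation (Cl2CHOMe, TiCl4, CH2Cl2, −78 → 0 °C) at the only free ring position gives 7, where the route is rejoined.

**Further compounds**

F1 | step 9 | racemic 2-ethenyl-6,7,8-trimethoxy-2-methyl-5-(SEM-oxy)-2H-chromene | COc1c(OCOCC[Si](C)(C)C)c2c(c(OC)c1OC)OC(C)(C=C)C=C2
F2 | step 9 | (2S)-2-ethenyl-6,7,8-trimethoxy-2-methyl-5-(SEM-oxy)-2H-chromene | COc1c(OCOCC[Si](C)(C)C)c2c(c(OC)c1OC)O[C@@](C)(C=C)C=C2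
F3 | step 8 | diethyl 2-[2-ethenyl-4,5,6-trimethoxy-3-(SEM-oxy)phenoxy]-2-methylpropanedioate | CCOC(=O)C(C)(Oc1c(C=C)c(OCOCC[Si](C)(C)C)c(OC)c(OC)c1OC)C(=O)OCC
F4 | step 8 | bis(diisobutylaluminium ethyl hemiacetal) of 2-[2-ethenyl-4,5,6-trimethoxy-3-(SEM-oxy)phenoxy]-2-methylpropanedial | CCOC(O[Al](CC(C)C)CC(C)C)C(C)(Oc1c(C=C)c(OCOCC[Si](C)(C)C)c(OC)c(OC)c1OC)C(OCC)O[Al](CC(C)C)CC(C)C
F5 | step 3 | diethyl 2-(2,3,4,5-tetramethoxyphenoxy)propanedioate | CCOC(=O)C(Oc1cc(OC)c(OC)c(OC)c1OC)C(=O)OCC
F6 | step 3 | diethyl 2-methyl-2-(2,3,4,5-tetramethoxyphenoxy)propanedioate | CCOC(=O)C(C)(Oc1cc(OC)c(OC)c(OC)c1OC)C(=O)OCC
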